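Late times are what I studied in the earlier runs: after a quick start the product only creeps, and in elm it creeps well short of the charge.

| setting | birch | elm | flask |
|---|---|---|---|
| electrophile | 0.60 M | 0.90 M | 1.2 M |
| nucleophile | 2.4 M | 2.4 M | 2.40 M |
| protic impurity | 1.2 M | 1.2 M | 1.20 M |
| remark | run made earlier | run made earlier |  |
| time |  |  | 50 min |

| run | time / min | electrophile / % | product / % |
|---|---|---|---|
| birch | 5.00 | 26 | 62 |
| birch | 10.0 | 16 | 72 |
| birch | 15.0 | 8 | 83 |
| birch | 20.0 | 10 | 81 |
| birch | 25.0 | 4 | 86 |
| birch | 30.0 | 6 | 88 |
| elm | 2.00 | 52 | 36 |
| elm | 6.00 | 27 | 55 |
| elm | 10.0 | 23 | 63 |
| elm | 15.0 | 21 | 65 |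
| elm | 25.0 | 15 | 70 |
| elm | 30.0 | 16 | 74 |

(standard deviation of a reading: 1.5 percentage points)

- what was read earlier has a scatter of 1.5 percentage points, one standard deviation
- what has gone from electrophile into another species counts as reacted, even if it can come back
- the earlier runs do not show how much of nucleophile is bound; that part of a forecast is a guess

- part of the electrophile that has reacted at 50 min
- share of the unused nucleophile that is free and not bound as protonated nucleophile, at 50 min

1. The puzzle: this flask holds twice as much nucleophile as electrophile, yet I expected its product to bend early.
2. I assumed that each protic impurity quenches one nucleophile and that each product costs two: one built in, one bound as protonated nucleophile. Setting the quench apart as a first charge on the nucleophile, I divided the rate of the remaining nucleophile use by the rate of product formation; on these assumptions that gives two, and time drops out.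
3. So I defined the covered fraction, the part of the electrophile charge that the unquenched nucleophile (the limiting reagent here) pays for at that price. For this flask it is 50.0%.
4. For elm it is 66.7%, and elm's product read 65% at 15.0 min, where its climb had slowed.
5. Elm's last reading puts 61.5% of the non-product part in electrophile; the rest is held elsewhere and counts as reacted. At the bend this flask would then have 69.2% reacted, with the creep still to add.

The forecast said 74% reacted and 20% free, on the ground that “the active nucleophile collapses”.

The simulation gave 80.4% reacted and 6.16% free.

    nucleophile + protic impurity → quenched reagent (k = 0.210 /M/s)
    nucleophile + acid set free ⇌ protonated nucleophile, settled at all times (K = 43.0 /M)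
    electrophile + nucleophile → acid set free + product (k = 0.00510 /M/s)
    electrophile ⇌ dormant form (K = 0.810, k = 0.00130 /s)

At 50.0 min this flask held 63.6% product, 14 percentage points above the covered fraction, so the creep added 11 points to my bend value. Acid set free stood at 0.354 M beside 0.409 M protonated nucleophile, so not every product had paid its second nucleophile. This flask was not at rest: at 500 min it has 90.8% reacted and 83.2% product, with protonated nucleophile down to 0.196 M.

With 1.4 M nucleophile and the other charges unchanged, the covered fraction is 8.33%. That neighbour gave 15.1% product and 53.2% reacted, with 38.1% in the dormant form.

The readings come from a simulation for substances that don't exist, noise included.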